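The constants are made up; the run is a simulation.

Start with the easy step: follow the open intermediate, which has two exits, and ask what each exit costs.

| setting | elm | cedar | birch | oak | ash |
|---|---|---|---|---|---|
| substrate | 0.50 mM (fed, over 25 s) | 0.50 mM | 0.50 mM | 0.50 mM (fed, over 25 s) | 0.50 mM (fed, over 2.5 s) |
| coupling partner | 0.900 equiv | 0.900 equiv | 0.900 equiv | 0.900 equiv | 0.900 equiv |
| second reagent | 1.00 equiv | 1.00 equiv (fed, over 25 s) | 1.00 equiv | 1.00 equiv | 1.00 equiv |
| capture agent | 0.500 mM | 0.500 mM | 0.500 mM | 0.500 mM | 0.500 mM |
| temperature | 50 °C | 50 °C | 50 °C |  | 50 °C |
| time | 1.0 min | 1.0 min | 1.0 min | 1.0 min | 1.0 min |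
| remark | all else is in the flask from the start; the feed brings no volume worth counting | all else is in the flask from the start; the feed brings no volume worth counting | everything together at the start | the addition at 20 °C, then warmed to 50 °C; the feed brings no volume worth counting | all else is in the flask from the start; the feed brings no volume worth counting |

    substrate + coupling partner → open intermediate (k1 = 180 M⁻¹ s⁻¹, Ea1 = 42.0 kJ mol⁻¹)
    second reagent + open intermediate → target (k2 = 2100 M⁻¹ s⁻¹, Ea2 = 38.0 kJ mol⁻¹)
    substrate + target → side product (k3 = 160 M⁻¹ s⁻¹, Ea3 = 50.0 kJ mol⁻¹)
    target → over-reaction product (k4 = 0.0068 s⁻¹, Ea4 = 91.0 kJ mol⁻¹)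
    open intermediate + capture agent → trapped intermediate (k5 = 630 M⁻¹ s⁻¹, Ea5 = 39.0 kJ mol⁻¹)
    (constants at 50 °C)

- percent here means substrate units held: one side product counts as two
- constants are those at 50 °C; use the activation energies for any other temperature

1. which flask leads in amount of target, in percent of the substrate charged ("all alike" within 1.5 percentage points) (elm / cedar / birch / oak / ash / all alike)
2. how much target is there at the end, in percent of the substrate charged: elm
3. how much target is there at the end, in percent of the substrate charged: cedar
4. how much target is there at the end, in percent of the substrate charged: birch
5. how much target is there at the end, in percent of the substrate charged: oak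
6. how much target is there at the end, in percent of the substrate charged: ash

Call the constant of the second reagent's step kR, here 2100 M⁻¹ s⁻¹, and that of the capture step kC, here 630 M⁻¹ s⁻¹. Write the two losses: c(second reagent) falls at kR·c(second reagent)·c(open intermediate), and c(capture agent) falls at kC·c(capture agent)·c(open intermediate). No other step touches either species. Divide one rate by the other and c(open intermediate) cancels, however fast it is being made. Integrate, with both species present from the start at one temperature: the logarithm of the fraction of second reagent left equals kR/kC times the logarithm of the fraction of capture agent left.

Name that ratio, 3.33, the split exponent; it is the selectivity factor of this pair. With both species in the flask from the start at one temperature, raise the fraction of capture agent left to this power and you have the fraction of second reagent left. So in elm, birch and ash the way substrate arrives moves the flask along one curve, not off it. Take the same exponent for oak, since 38.0 kJ mol⁻¹ and 39.0 kJ mol⁻¹ nearly match. Leave cedar out: its second reagent arrives over 25 s, so the integration does not apply.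

Now put a number on the curve. At the start of birch, capture takes a share 23.1 % of the open intermediate. Suppose the whole coupling partner passes through, 0.450 mM. Hold that start share through the run, as a rough estimate: the fraction of capture agent left is then 0.792, and the curve leaves 46.0 % of the second reagent. That is my reckoning, and it stops there. In birch, the target's half-life against attack by substrate alone, with substrate as charged, is 0.14 min, short against the 1.0 min run, and the curve says nothing about that loss.

The forecast does go on to the target, which my reckoning does not. It names oak as the leader, with 20.4 % in elm, 13.5 % in cedar, 18 % in birch, 21.5 % in oak and 18.3 % in ash. Its grounds for cedar: “Feeding the second reagent in cedar starves the open intermediate of its partner”.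

The simulation gives oak as the leader, with 19.8 % in elm, 15.1 % in cedar, 18.1 % in birch, 21.5 % in oak and 18.3 % in ash; oak's lead over elm is 1.7 percentage points, just beyond the margin. Apply the exponent to oak: 82.5 % of the capture agent left gives 52.7 % of the second reagent, and the flask holds 52.4 %. Apply it to the neighbour of oak charged with 0.20 mM of capture agent: 78.6 % left gives 44.8 %, and that flask holds 44.5 %. Its trapped intermediate is 8.58 %, and its target at 1.00 min is 25.9 %.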